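The galloyl ester at O7 is cut first. Ring A is then opened at C6-C7 and C7-C8, which removes C7 as carbon monoxide and leaves ring C as a dihydropyran with an acetoxymethyl arm (C8) on C8a and a 1-benzyloxyvinyl arm (C5=C6) on C4a.
Enabling feature: in ring A only C7 carries an acylated oxygen, and it sits between the two unsubstituted CH positions C6 and C8. A carbonylative benzannulation therefore delivers O7 as an ester while O5 and O1 are ethers.
Ring C is cut at O1-C8a and C4-C4a into a C2-C3-C4 iodohydrin and a 4-silyloxyacetoacetate (C5, C4a, C8a, C8); C6 is added by methylenation of the C5 ester.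
Forward order: ring B comes with the aldehyde, ring C closes by alkylation and cyclodehydration, ring A closes around CO, the galloyl ring is attached last, and eight benzyl groups are removed in one hydrogenolysis.
Stereochemistry: C2 and C3 are set together in one Evans syn glycolate aldol under control of (S)-4-benzyloxazolidin-2-one. The syn relation becomes 2,3-cis because the C2-O bond is never broken.

Key step: step 11

Assumption: flavan numbering (O1, C2, C3, C4, C4a, C5 to C8, C8a) is used for these atoms in every intermediate, and (tert-butyldimethylsilyloxy)acetaldehyde and benzyl diazoacetate are taken as commercial reagents.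

Step 1
Reactants: 1 (S)-4-benzyl-1,3-oxazolidin-2-one; 2 benzyloxyacetyl chloride
Product: 4 (S)-4-benzyl-3-[(benzyloxy)acetyl]-1,3-oxazolidin-2-one, via N-lithio oxazolidinone 3 (not isolated)
Conditions: n-BuLi, THF, −78 °C; then 2, −78 → 0 °C
Reagents that add atoms: none
Why: N-acylation of a lithiated oxazolidinone by an acid chloride is the standard entry to glycolate imides and leaves the auxiliary stereocentre untouched.

Step 2
Reactants: 4 (S)-4-benzyl-3-[(benzyloxy)acetyl]-1,3-oxazolidin-2-one; 5 3,4,5-tris(benzyloxy)benzaldehyde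
Product: 8 (4S)-4-benzyl-3-{(2S,3R)-2-(benzyloxy)-3-hydroxy-3-[3,4,5-tris(benzyloxy)phenyl]propanoyl}-1,3-oxazolidin-2-one, via Z-dibutylboron enolate 6 (not isolated), via boron aldolate 7 (not isolated)
Conditions: Bu2BOTf, NEt3, CH2Cl2, −78 → 0 °C; 5, −78 → 0 °C; then H2O2, MeOH, pH 7 buffer, 0 °C
Reagents that add atoms: none
Why: Evans syn aldol reaction, in which the Z-boron enolate 6 reacts through a chair Zimmerman-Traxler transition state on the face turned away from the benzyl group of the (S)-auxiliary, so that C3 (alpha carbon) and C2 (carbinol carbon) are set together, the absolute sense coming from the auxiliary and the syn relation (later 2,3-cis in ring C) from the enolate geometry.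

Step 3
Reactants: 8 syn aldol imide
Product: 9 (1R,2R)-2-(benzyloxy)-1-[3,4,5-tris(benzyloxy)phenyl]propane-1,3-diol
Conditions: LiBH4, MeOH, THF, 0 °C
Reagents that add atoms: none
Why: Reductive cleavage of the imide by LiBH4 attacks the exocyclic carbonyl, turns it into the C4 hydroxymethyl group without epimerisation at C3 and gives back the auxiliary.

Step 4
Reactants: 9 (1R,2R)-diol
Product: 10 (1R,2S)-2-(benzyloxy)-3-iodo-1-[3,4,5-tris(benzyloxy)phenyl]propan-1-ol
Conditions: I2, PPh3, imidazole, CH2Cl2, 0 °C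
Reagents that add atoms: iodine, [I][I]
Why: Garegg-Samuelsson (Appel-type) iodination is an SN2 process at the activated carbinol carbon and therefore takes the unhindered primary hydroxyl at C4 in preference to the secondary benzylic one at C2, whose configuration is not touched (the descriptor at C3 changes only by priority).

Step 5
Reactants: 11 (tert-butyldimethylsilyloxy)acetaldehyde; 12 benzyl diazoacetate
Product: 13 benzyl 4-[(tert-butyldimethylsilyl)oxy]-3-oxobutanoate
Conditions: SnCl2 (10 mol %), CH2Cl2, rt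
Reagents that add atoms: none
Why: Roskamp reaction, in which SnCl2 activates the aldehyde for addition of the diazo ester and a 1,2-hydride shift with loss of N2 gives, in one operation that silyl ethers tolerate, the beta-keto ester holding C8, C8a, C4a and C5.

Step 6
Reactants: 10 (1R,2S)-iodohydrin; 13 benzyl 4-[(tert-butyldimethylsilyl)oxy]-3-oxobutanoate
Product: 14 benzyl 2-{(2R,3R)-2-(benzyloxy)-3-hydroxy-3-[3,4,5-tris(benzyloxy)phenyl]propyl}-4-[(tert-butyldimethylsilyl)oxy]-3-oxobutanoate (both epimers at C4a)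
Conditions: Cs2CO3, DMF, 45 °C
Reagents that add atoms: none
Why: Acetoacetic ester alkylation, in which the soft carbon nucleophile formed from 13 and carbonate displaces the primary iodide by SN2 to make C4-C4a, the far less acidic C2 hydroxyl stays protonated, and the unselective new centre C4a is erased in step 7.

Step 7
Reactants: 14 hydroxy keto ester
Product: 16 benzyl (2R,3R)-3-(benzyloxy)-6-{[(tert-butyldimethylsilyl)oxy]methyl}-2-[3,4,5-tris(benzyloxy)phenyl]-3,4-dihydro-2H-pyran-5-carboxylate, via cyclic hemiketal 15 (not isolated)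
Conditions: PPTS (cat.), 4 Å MS, toluene, 60 °C
Reagents that add atoms: none
Why: Acid-catalysed cyclodehydration of a delta-hydroxy beta-keto ester, in which the C2 hydroxyl adds 6-exo-trig to the ketone C8a and water is lost towards the acidic C4a-H to give the conjugated vinylogous carbonate, with the C2-O bond kept and hence retention at C2.

Step 8
Reactants: 16 dihydropyran benzyl ester
Product: 17 {[(2R,3R)-3-(benzyloxy)-5-[1-(benzyloxy)ethenyl]-2-[3,4,5-tris(benzyloxy)phenyl]-3,4-dihydro-2H-pyran-6-yl]methoxy}(tert-butyl)dimethylsilane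
Conditions: Cp2TiMe2, toluene, 75 °C, dark; filtration through basic alumina
Reagents that add atoms: dimethyltitanocene Cp2TiMe2, [CH3-].[CH3-].[CH-]1C=CC=C1.[CH-]1C=CC=C1.[Ti+4]
Why: Petasis olefination, in which Cp2TiMe2 loses methane on heating to Cp2Ti=CH2 and this methylenates the only carbonyl group of 16, as it does other alpha,beta-unsaturated esters, to give the 2-alkoxy-1,3-diene with C6 in a non-acidic medium that spares both enol ethers.

Step 9
Reactants: 17 silyl-protected benzyl dienol ether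
Product: 18 [(2R,3R)-3-(benzyloxy)-5-[1-(benzyloxy)ethenyl]-2-[3,4,5-tris(benzyloxy)phenyl]-3,4-dihydro-2H-pyran-6-yl]methanol
Conditions: Bu4NF, THF, 0 °C
Reagents that add atoms: none
Why: Fluoride-induced desilylation runs under mildly basic conditions, which the acid-sensitive bis(enol ether) and the benzyl ethers tolerate.

Step 10
Reactants: 18 dienyl allylic alcohol
Product: 19 [(2R,3R)-3-(benzyloxy)-5-[1-(benzyloxy)ethenyl]-2-[3,4,5-tris(benzyloxy)phenyl]-3,4-dihydro-2H-pyran-6-yl]methyl acetate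
Conditions: Ac2O, NEt3, DMAP (cat.), CH2Cl2, 0 °C; silica deactivated with NEt3
Reagents that add atoms: acetic anhydride, CC(=O)OC(C)=O
Why: DMAP-catalysed acetylation of a primary allylic alcohol in basic medium installs the leaving group for palladium without endangering the enol ethers.

Step 11
Reactants: 19 dienyl allylic acetate
Product: 23 (2R,3R)-3,5-bis(benzyloxy)-2-[3,4,5-tris(benzyloxy)phenyl]-3,4-dihydro-2H-chromen-7-yl acetate, via dienylketene 20 (not isolated), via cyclohexadienone 21 (not isolated), via C7 phenol 22 (not isolated)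
Conditions: PdCl2(PPh3)2 (5 mol %), CO (60 atm), NEt3, Ac2O, toluene, 140 °C, autoclave
Reagents that add atoms: carbon monoxide, [C-]#[O+]; acetic anhydride, CC(=O)OC(C)=O
Why: Zerovalent palladium, formed from PdCl2(PPh3)2 under CO and NEt3, adds oxidatively to the allylic C8-OAc bond of 19 to give a π-allyl complex spanning C8, C8a and C4a, and CO inserts at C8 so that the acyl carbon becomes C7 (bond C7-C8). NEt3 takes the acidified proton at C8, dienylketene 20 leaves the metal and zerovalent palladium is returned. Ring A closes by thermal disrotatory 6π electrocyclisation of the triene C7=C8-C8a=C4a-C5=C6 (bond C6-C7) to cyclohexadienone 21, a polar 6-endo-trig attack of the electron-rich enol ether carbon C6 on the acyl complex leading to the same dienone; enolisation gives phenol 22 and Ac2O traps it as 23. The closest known reaction type is the palladium-catalysed cyclocarbonylation of 2,4-pentadienyl acetates to phenyl acetates (and of cinnamyl acetates to 1-naphthyl acetates) with the same set of reagents. No stereocentre is formed, and C2 and C3 lie outside the reacting π system and carry no acidic hydrogen, so they should pass unchanged. The step needs site selectivity in the CO insertion, secured because C8 is a primary allyl terminus and C4a a fully substituted one, and a cis placement of the two arms, secured by the endocyclic C4a=C8a double bond of ring C; the three oxygens of ring A thereby come out differentiated, O7 as an ester and O5 and O1 as ethers.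

Step 12
Reactants: 23 penta-O-benzyl epigallocatechin 7-acetate
Product: 22 (2R,3R)-3,5-bis(benzyloxy)-2-[3,4,5-tris(benzyloxy)phenyl]-3,4-dihydro-2H-chromen-7-ol
Conditions: K2CO3 (cat.), MeOH/THF, 0 °C
Reagents that add atoms: none
Why: Base-catalysed methanolysis (transesterification) removes the only ester of 23, an activated aryl acetate, while all ethers are inert.

Step 13
Reactants: 22 C7 phenol; 24 3,4,5-tris(benzyloxy)benzoic acid
Product: 25 (2R,3R)-3,5-bis(benzyloxy)-2-[3,4,5-tris(benzyloxy)phenyl]-3,4-dihydro-2H-chromen-7-yl 3,4,5-tris(benzyloxy)benzoate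
Conditions: DCC, DMAP, CH2Cl2, rt
Reagents that add atoms: none
Why: Steglich esterification, in which DCC activates acid 24 and DMAP passes the acyl group to the only free hydroxyl of 22, the C7 phenol.

Step 14
Reactants: 25 octa-O-benzyl epigallocatechin 7-O-gallate
Product: 26 epigallocatechin 7-O-gallate, (2R,3R)-3,5-dihydroxy-2-(3,4,5-trihydroxyphenyl)-3,4-dihydro-2H-chromen-7-yl 3,4,5-trihydroxybenzoate
Conditions: H2 (1 atm), Pd(OH)2/C, THF/MeOH, rt
Reagents that add atoms: none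
Why: Hydrogenolysis of benzyl ethers over Pd(OH)2/C cleaves all eight O-benzyl groups under neutral conditions of the kind used for perbenzylated flavan-3-ol gallates, which spare the aryl ester and the C2-O1 bond, so C2 and C3 keep their configuration.

Compound list
1 | (S)-4-benzyl-1,3-oxazolidin-2-one | O=C1N[C@@H](Cc2ccccc2)CO1 | starting material
2 | benzyloxyacetyl chloride | O=C(Cl)COCc1ccccc1 | starting material
3 | N-lithio (S)-4-benzyl-1,3-oxazolidin-2-one | [Li]N1C(=O)OC[C@@H]1Cc1ccccc1 | intermediate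
4 | (S)-4-benzyl-3-[(benzyloxy)acetyl]-1,3-oxazolidin-2-one | O=C(COCc1ccccc1)N1C(=O)OC[C@@H]1Cc1ccccc1 | intermediate
5 | 3,4,5-tris(benzyloxy)benzaldehyde | O=Cc1cc(OCc2ccccc2)c(OCc2ccccc2)c(OCc2ccccc2)c1 | starting material
6 | Z-dibutylboron enolate of 4 | CCCCB(CCCC)O/C(=C\OCc1ccccc1)N1C(=O)OC[C@@H]1Cc1ccccc1 | intermediate
7 | dibutylboron aldolate of 8 | O=C([C@@H](OCc1ccccc1)[C@H](OB(CCCC)CCCC)c1cc(OCc2ccccc2)c(OCc2ccccc2)c(OCc2ccccc2)c1)N1C(=O)OC[C@@H]1Cc1ccccc1 | intermediate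
8 | (4S)-4-benzyl-3-{(2S,3R)-2-(benzyloxy)-3-hydroxy-3-[3,4,5-tris(benzyloxy)phenyl]propanoyl}-1,3-oxazolidin-2-one | O=C([C@@H](OCc1ccccc1)[C@H](O)c1cc(OCc2ccccc2)c(OCc2ccccc2)c(OCc2ccccc2)c1)N1C(=O)OC[C@@H]1Cc1ccccc1 | intermediate
9 | (1R,2R)-2-(benzyloxy)-1-[3,4,5-tris(benzyloxy)phenyl]propane-1,3-diol | OC[C@@H](OCc1ccccc1)[C@H](O)c1cc(OCc2ccccc2)c(OCc2ccccc2)c(OCc2ccccc2)c1 | intermediate
10 | (1R,2S)-2-(benzyloxy)-3-iodo-1-[3,4,5-tris(benzyloxy)phenyl]propan-1-ol | IC[C@@H](OCc1ccccc1)[C@H](O)c1cc(OCc2ccccc2)c(OCc2ccccc2)c(OCc2ccccc2)c1 | intermediate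
11 | (tert-butyldimethylsilyloxy)acetaldehyde | CC(C)(C)[Si](C)(C)OCC=O | starting material
12 | benzyl diazoacetate | [N-]=[N+]=CC(=O)OCc1ccccc1 | starting material
13 | benzyl 4-[(tert-butyldimethylsilyl)oxy]-3-oxobutanoate | CC(C)(C)[Si](C)(C)OCC(=O)CC(=O)OCc1ccccc1 | intermediate
14 | benzyl 2-{(2R,3R)-2-(benzyloxy)-3-hydroxy-3-[3,4,5-tris(benzyloxy)phenyl]propyl}-4-[(tert-butyldimethylsilyl)oxy]-3-oxobutanoate (C4a epimers) | CC(C)(C)[Si](C)(C)OCC(=O)C(C[C@@H](OCc1ccccc1)[C@H](O)c1cc(OCc2ccccc2)c(OCc2ccccc2)c(OCc2ccccc2)c1)C(=O)OCc1ccccc1 | intermediate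
15 | cyclic hemiketal of 14 (tetrahydropyran-2-ol, C8a and C4a unassigned) | CC(C)(C)[Si](C)(C)OCC1(O)O[C@H](c2cc(OCc3ccccc3)c(OCc3ccccc3)c(OCc3ccccc3)c2)[C@H](OCc2ccccc2)CC1C(=O)OCc1ccccc1 | intermediate
16 | benzyl (2R,3R)-3-(benzyloxy)-6-{[(tert-butyldimethylsilyl)oxy]methyl}-2-[3,4,5-tris(benzyloxy)phenyl]-3,4-dihydro-2H-pyran-5-carboxylate | CC(C)(C)[Si](C)(C)OCC1=C(C(=O)OCc2ccccc2)C[C@@H](OCc2ccccc2)[C@@H](c2cc(OCc3ccccc3)c(OCc3ccccc3)c(OCc3ccccc3)c2)O1 | intermediate
17 | {[(2R,3R)-3-(benzyloxy)-5-[1-(benzyloxy)ethenyl]-2-[3,4,5-tris(benzyloxy)phenyl]-3,4-dihydro-2H-pyran-6-yl]methoxy}(tert-butyl)dimethylsilane | CC(C)(C)[Si](C)(C)OCC1=C(C(=C)OCc2ccccc2)C[C@@H](OCc2ccccc2)[C@@H](c2cc(OCc3ccccc3)c(OCc3ccccc3)c(OCc3ccccc3)c2)O1 | intermediate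
18 | [(2R,3R)-3-(benzyloxy)-5-[1-(benzyloxy)ethenyl]-2-[3,4,5-tris(benzyloxy)phenyl]-3,4-dihydro-2H-pyran-6-yl]methanol | OCC1=C(C(=C)OCc2ccccc2)C[C@@H](OCc2ccccc2)[C@@H](c2cc(OCc3ccccc3)c(OCc3ccccc3)c(OCc3ccccc3)c2)O1 | intermediate
19 | [(2R,3R)-3-(benzyloxy)-5-[1-(benzyloxy)ethenyl]-2-[3,4,5-tris(benzyloxy)phenyl]-3,4-dihydro-2H-pyran-6-yl]methyl acetate | CC(=O)OCC1=C(C(=C)OCc2ccccc2)C[C@@H](OCc2ccccc2)[C@@H](c2cc(OCc3ccccc3)c(OCc3ccccc3)c(OCc3ccccc3)c2)O1 | intermediate
20 | dienylketene, 2-[(2R,3R)-3-(benzyloxy)-5-[1-(benzyloxy)ethenyl]-2-[3,4,5-tris(benzyloxy)phenyl]-3,4-dihydro-2H-pyran-6-yl]ethenone | O=C=CC1=C(C(=C)OCc2ccccc2)C[C@@H](OCc2ccccc2)[C@@H](c2cc(OCc3ccccc3)c(OCc3ccccc3)c(OCc3ccccc3)c2)O1 | intermediate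
21 | cyclohexadienone, (2R,3R)-3,5-bis(benzyloxy)-2-[3,4,5-tris(benzyloxy)phenyl]-3,4-dihydro-2H-chromen-7(6H)-one | O=C1C=C2O[C@H](c3cc(OCc4ccccc4)c(OCc4ccccc4)c(OCc4ccccc4)c3)[C@H](OCc3ccccc3)CC2=C(OCc2ccccc2)C1 | intermediate
22 | (2R,3R)-3,5-bis(benzyloxy)-2-[3,4,5-tris(benzyloxy)phenyl]-3,4-dihydro-2H-chromen-7-ol | Oc1cc(OCc2ccccc2)c2c(c1)O[C@H](c1cc(OCc3ccccc3)c(OCc3ccccc3)c(OCc3ccccc3)c1)[C@H](OCc1ccccc1)C2 | intermediate
23 | (2R,3R)-3,5-bis(benzyloxy)-2-[3,4,5-tris(benzyloxy)phenyl]-3,4-dihydro-2H-chromen-7-yl acetate | CC(=O)Oc1cc(OCc2ccccc2)c2c(c1)O[C@H](c1cc(OCc3ccccc3)c(OCc3ccccc3)c(OCc3ccccc3)c1)[C@H](OCc1ccccc1)C2 | intermediate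
24 | 3,4,5-tris(benzyloxy)benzoic acid | O=C(O)c1cc(OCc2ccccc2)c(OCc2ccccc2)c(OCc2ccccc2)c1 | starting material
25 | (2R,3R)-3,5-bis(benzyloxy)-2-[3,4,5-tris(benzyloxy)phenyl]-3,4-dihydro-2H-chromen-7-yl 3,4,5-tris(benzyloxy)benzoate | O=C(Oc1cc(OCc2ccccc2)c2c(c1)O[C@H](c1cc(OCc3ccccc3)c(OCc3ccccc3)c(OCc3ccccc3)c1)[C@H](OCc1ccccc1)C2)c1cc(OCc2ccccc2)c(OCc2ccccc2)c(OCc2ccccc2)c1 | intermediate
26 | epigallocatechin 7-O-gallate, (2R,3R) | O=C(Oc1cc(O)c2c(c1)O[C@H](c1cc(O)c(O)c(O)c1)[C@H](O)C2)c1cc(O)c(O)c(O)c1 | target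

Total step count: 14. Longest linear sequence: 13 steps (steps 1 to 4 and 6 to 14); step 5 is a one-step side branch.

Steps most likely to fail

Step 11 (cyclocarbonylation).
- Several processes may outrun CO insertion at 140 °C. They are beta-hydride elimination of the π-allyl complex towards C4, a thermal 1,5-hydrogen shift from C8 to C6 in the cis-dienyl system, and hydrolysis or oligomerisation of the bis(enol ether).
- The fallback forms the two bonds to C7 in separate, milder operations. CO still supplies C7.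
- It sets out from alcohol 18. ClCO2Me and pyridine give the allylic methyl carbonate F1.
- Decarboxylative carbonylation of this allylic carbonate (Pd(OAc)2, PPh3, CO 20 atm, THF, 50 °C) forms C7-C8 and gives the methyl dienylacetate F2.
- LiOH in aqueous THF, with careful acidification to pH 5, gives the dienylacetic acid F3.
- Heating F3 in Ac2O with NaOAc, the classical benzannulation of 3,5-dienoic acids, dehydrates it to dienylketene 20. This closes and is acetylated as in step 11, so the route is rejoined at 23.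

Step 6 (alkylation).
- SN2 displacement at a primary carbon next to an alkoxy-bearing branch may be slow.
- O-alkylation, lactonisation onto the benzyl ester, or retro-Claisen acyl transfer to the free C2 hydroxyl may then take over.
- The fallback makes C4-C4a by condensation and reduction instead of substitution.
- It sets out from diol 9. TEMPO with PhI(OAc)2 oxidises only the primary alcohol to the hydroxy aldehyde F4.
- Knoevenagel condensation of F4 with 13 (piperidinium acetate, 4 Å MS, CH2Cl2) gives the alkylidene keto ester F5.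
- Conjugate reduction of F5 with the Hantzsch ester returns to the route at 14.

Step 8 (methylenation).
- The carbonyl group of 16 is hindered and electron-rich (a vinylogous carbonate), so methylenation may be sluggish.
- The product may be lost by hydrolysis of the new enol ether on isolation.
- In the fallback C6 arrives as a methyl group and the diene is made by enolisation.
- It sets out from 16. MeNHOMe·HCl with i-PrMgCl gives the Weinreb amide F6, and MeMgBr gives the methyl ketone F7.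
- Bu4NF then gives the keto alcohol F8, and Ac2O with pyridine gives the keto acetate F9.
- i-Pr3SiOTf with NEt3 silylates the vinylogous ester oxygen and removes a methyl proton, giving the triisopropylsilyl dienol ether F10.
- F10 is submitted to the conditions of step 11 and should give the 5-silyl ether 7-acetate F11.
- Bu4NF buffered with AcOH frees the C5 phenol F12, and a Mitsunobu etherification with benzyl alcohol (PPh3, DIAD) rejoins the route at 23.

Further compounds
F1 | step 11 | [(2R,3R)-3-(benzyloxy)-5-[1-(benzyloxy)ethenyl]-2-[3,4,5-tris(benzyloxy)phenyl]-3,4-dihydro-2H-pyran-6-yl]methyl methyl carbonate | COC(=O)OCC1=C(C(=C)OCc2ccccc2)C[C@@H](OCc2ccccc2)[C@@H](c2cc(OCc3ccccc3)c(OCc3ccccc3)c(OCc3ccccc3)c2)O1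
F2 | step 11 | methyl 2-[(2R,3R)-3-(benzyloxy)-5-[1-(benzyloxy)ethenyl]-2-[3,4,5-tris(benzyloxy)phenyl]-3,4-dihydro-2H-pyran-6-yl]acetate | COC(=O)CC1=C(C(=C)OCc2ccccc2)C[C@@H](OCc2ccccc2)[C@@H](c2cc(OCc3ccccc3)c(OCc3ccccc3)c(OCc3ccccc3)c2)O1
F3 | step 11 | 2-[(2R,3R)-3-(benzyloxy)-5-[1-(benzyloxy)ethenyl]-2-[3,4,5-tris(benzyloxy)phenyl]-3,4-dihydro-2H-pyran-6-yl]acetic acid | OC(=O)CC1=C(C(=C)OCc2ccccc2)C[C@@H](OCc2ccccc2)[C@@H](c2cc(OCc3ccccc3)c(OCc3ccccc3)c(OCc3ccccc3)c2)O1
F4 | step 6 | (2S,3R)-2-(benzyloxy)-3-hydroxy-3-[3,4,5-tris(benzyloxy)phenyl]propanal | O=C[C@@H](OCc1ccccc1)[C@H](O)c1cc(OCc2ccccc2)c(OCc2ccccc2)c(OCc2ccccc2)c1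
F5 | step 6 | benzyl 2-{(2R,3R)-2-(benzyloxy)-3-hydroxy-3-[3,4,5-tris(benzyloxy)phenyl]propylidene}-4-[(tert-butyldimethylsilyl)oxy]-3-oxobutanoate (alkene geometry unassigned) | CC(C)(C)[Si](C)(C)OCC(=O)C(=C[C@@H](OCc1ccccc1)[C@H](O)c1cc(OCc2ccccc2)c(OCc2ccccc2)c(OCc2ccccc2)c1)C(=O)OCc1ccccc1
F6 | step 8 | (2R,3R)-3-(benzyloxy)-6-{[(tert-butyldimethylsilyl)oxy]methyl}-N-methoxy-N-methyl-2-[3,4,5-tris(benzyloxy)phenyl]-3,4-dihydro-2H-pyran-5-carboxamide | CC(C)(C)[Si](C)(C)OCC1=C(C(=O)N(C)OC)C[C@@H](OCc2ccccc2)[C@@H](c2cc(OCc3ccccc3)c(OCc3ccccc3)c(OCc3ccccc3)c2)O1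
F7 | step 8 | 1-[(2R,3R)-3-(benzyloxy)-6-{[(tert-butyldimethylsilyl)oxy]methyl}-2-[3,4,5-tris(benzyloxy)phenyl]-3,4-dihydro-2H-pyran-5-yl]ethanone | CC(C)(C)[Si](C)(C)OCC1=C(C(C)=O)C[C@@H](OCc2ccccc2)[C@@H](c2cc(OCc3ccccc3)c(OCc3ccccc3)c(OCc3ccccc3)c2)O1
F8 | step 8 | 1-[(2R,3R)-3-(benzyloxy)-6-(hydroxymethyl)-2-[3,4,5-tris(benzyloxy)phenyl]-3,4-dihydro-2H-pyran-5-yl]ethanone | OCC1=C(C(C)=O)C[C@@H](OCc2ccccc2)[C@@H](c2cc(OCc3ccccc3)c(OCc3ccccc3)c(OCc3ccccc3)c2)O1
F9 | step 8 | [(2R,3R)-5-acetyl-3-(benzyloxy)-2-[3,4,5-tris(benzyloxy)phenyl]-3,4-dihydro-2H-pyran-6-yl]methyl acetate | CC(=O)OCC1=C(C(C)=O)C[C@@H](OCc2ccccc2)[C@@H](c2cc(OCc3ccccc3)c(OCc3ccccc3)c(OCc3ccccc3)c2)O1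
F10 | step 8 | [(2R,3R)-3-(benzyloxy)-2-[3,4,5-tris(benzyloxy)phenyl]-5-{1-[(triisopropylsilyl)oxy]ethenyl}-3,4-dihydro-2H-pyran-6-yl]methyl acetate | CC(=O)OCC1=C(C(=C)O[Si](C(C)C)(C(C)C)C(C)C)C[C@@H](OCc2ccccc2)[C@@H](c2cc(OCc3ccccc3)c(OCc3ccccc3)c(OCc3ccccc3)c2)O1
F11 | step 8 | (2R,3R)-3-(benzyloxy)-2-[3,4,5-tris(benzyloxy)phenyl]-5-[(triisopropylsilyl)oxy]-3,4-dihydro-2H-chromen-7-yl acetate | CC(=O)Oc1cc(O[Si](C(C)C)(C(C)C)C(C)C)c2c(c1)O[C@H](c1cc(OCc3ccccc3)c(OCc3ccccc3)c(OCc3ccccc3)c1)[C@H](OCc1ccccc1)C2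
F12 | step 8 | (2R,3R)-3-(benzyloxy)-5-hydroxy-2-[3,4,5-tris(benzyloxy)phenyl]-3,4-dihydro-2H-chromen-7-yl acetate | CC(=O)Oc1cc(O)c2c(c1)O[C@H](c1cc(OCc3ccccc3)c(OCc3ccccc3)c(OCc3ccccc3)c1)[C@H](OCc1ccccc1)C2
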